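**Plan**

1. Retrosynthesis cuts C1–C14 (eleven-membered ring, Ni/Cr closure), then C11–C12 (crotylboration), C9–C10 (Claisen), C1–C15 and C15–C17 of ring A (Grignard opening of an enol lactone, then aldol). The last cut is C4–C16 of the cyclopentane, a retro-Wolff ring expansion to a 2,2-disubstituted cyclohexanone that is (R)-carvone plus a propargyl group.
2. Enabling feature: in the cyclopentane C4–C5–C6–C7–C16 the quaternary C4 (methyl C18) sits next to C16–H, and C16 carries ring-A carbon C15, which can stand at the carboxylic acid level. That is the product pattern of a Wolff contraction of a 6,6-disubstituted 2-diazocyclohexanone. In carvone the carbonyl carbon (→C15) lies between the methyl-bearing carbon (→C4) and the only enolisable CH2 (→C16), and the isopropenyl carbon (→C7, with C8, C19, C9) is already in place.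
3. Forward order: carvone six-membered ring → cyclopentane (ring contraction) → ring A cyclohexenone → C9–C14 chain → eleven-membered ring → C14 carbinol.
4. Stereochemistry: C7 from (R)-carvone; C4 by axial alkylation cis to isopropenyl; C16 by face-selective protonation after the Wolff shift, then held in a cis-fused lactone; C3 by equilibration and C2 by hydroxyl-directed reduction; C11/C12 by reagent-controlled crotylboration; C14 by CBS reduction.

Key step: step 3

Remark (numbering used in the text, trinervitane skeleton): ring A = C1(=C15)–C2–C3–C4–C16; cyclopentane = C4–C5–C6–C7–C16; eleven-membered ring = C1, C15, C16, C7, C8–C14; C17 is the methyl on C15, C18 the methyl on C4, C19 the methylene on C8, C20 the methyl on C12.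

**Step 1**
Reactants: 1 (R)-(−)-carvone
Product: 3 (2R,5R)-2-methyl-5-(prop-1-en-2-yl)-2-(prop-2-yn-1-yl)cyclohexan-1-one, via lithium enolate 2 (not isolated)
Conditions: L-Selectride (LiBH(s-Bu)3), THF, −78 °C; then propargyl bromide, DMPU, −78 to 25 °C
Reagents that add atoms: propargyl bromide, C#CCBr
Why: Conjugate hydride delivery gives the C1–C2 enolate regiospecifically, and its alkylation (reductive alkylation of an enone) should proceed by axial attack through a chair-like transition state on the face cis to the equatorial isopropenyl group, setting quaternary C4 with the propargyl arm cis to the isopropenyl group.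

**Step 2**
Reactants: 3 (2R,5R)-2-methyl-5-(prop-1-en-2-yl)-2-(prop-2-yn-1-yl)cyclohexan-1-one
Product: 5 (3S,6R)-2-diazo-6-methyl-3-(prop-1-en-2-yl)-6-(prop-2-yn-1-yl)cyclohexan-1-one, via trifluoroacetyl ketone 4 (not isolated)
Conditions: LiHMDS, THF, −78 °C; CF3CO2CH2CF3; aq. HCl work-up; then 4-acetamidobenzenesulfonyl azide, Et3N, H2O (1 equiv), MeCN, 25 °C
Reagents that add atoms: 4-acetamidobenzenesulfonyl azide, CC(=O)Nc1ccc(cc1)S(=O)(=O)N=[N+]=[N-]
Why: Only one α-carbon of ketone 3 (future C16) is enolisable, so kinetic trifluoroacetylation followed by deacylative (Regitz-type) diazo transfer should install the diazo group regiospecifically without touching a stereocentre.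

**Step 3**
Reactants: 5 (3S,6R)-2-diazo-6-methyl-3-(prop-1-en-2-yl)-6-(prop-2-yn-1-yl)cyclohexan-1-one
Product: 7 (1R,2R,5R)-2-methyl-5-(prop-1-en-2-yl)-2-(prop-2-yn-1-yl)cyclopentane-1-carboxylic acid, via ketene 6 (not isolated)
Conditions: hν (medium-pressure Hg lamp, Pyrex, λ > 300 nm), THF–H2O (4:1), Et3N, 0 °C
Reagents that add atoms: water, O
Why: Photolysis of the s-cis-locked cyclic α-diazo ketone expels N2 with 1,2-shift of the C4–C15 bond to the diazo carbon C16 (Wolff rearrangement), so the six-membered carvone ring contracts to the cyclopentane C4–C5–C6–C7–C16 and ketene 6 is trapped by water as acid 7; the closest known reaction type is the photochemical ring contraction of 2-diazocycloalkanones flanked by a quaternary carbon to cycloalkanecarboxylic acids. The five-membered ring is formed by this 1,2-alkyl shift and not by a cyclisation, so no ring-closure mode applies; the migrating quaternary C4 keeps its configuration and C7 is untouched. The new stereocentre C16 arises when the ketene hydrate (ene-1,1-diol) ketonises, and protonation should occur on the face anti to the two cis substituents that flank it (the propargyl arm on C4 and the isopropenyl group on C7), placing the carboxyl group cis to both. The step needs the Wolff shift to win over carbene 1,2-hydride shift or C–H insertion and needs C4 alone to migrate; the fixed s-cis geometry of the cyclic diazo ketone and the single acyl substituent secure both. Et3N keeps the product acid from protonating unreacted diazo ketone, and light above 300 nm is absorbed only by the diazo ketone, so the alkyne and the alkene should survive.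

**Step 4**
Reactants: 7 (1R,2R,5R)-2-methyl-5-(prop-1-en-2-yl)-2-(prop-2-yn-1-yl)cyclopentane-1-carboxylic acid
Product: 8 (4aR,7R,7aR)-4a-methyl-3-methylidene-7-(prop-1-en-2-yl)hexahydrocyclopenta[c]pyran-1(3H)-one
Conditions: AuCl (5 mol %), K2CO3 (10 mol %), MeCN, 25 °C
Reagents that add atoms: none
Why: Monovalent gold activates the terminal alkyne toward 6-exo-dig anti-oxyauration by the cis-disposed carboxyl group (cycloisomerisation of a 5-alkynoic acid), which should give the cis-fused exo-methylene δ-lactone with the C–O bond at the internal alkyne carbon (future C2) and leave the three stereocentres untouched.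

**Step 5**
Reactants: 8 (4aR,7R,7aR)-4a-methyl-3-methylidene-7-(prop-1-en-2-yl)hexahydrocyclopenta[c]pyran-1(3H)-one
Product: 10 (1R,3aR,7aR)-7-hydroxy-3a,7-dimethyl-1-(prop-1-en-2-yl)octahydro-5H-inden-5-one (carbinol configuration at C15 not controlled), via keto enolate 9 (not isolated)
Conditions: MeMgBr (1.05 equiv), THF, −78 to 0 °C; sat. aq. NH4Cl
Reagents that add atoms: methylmagnesium bromide, C[Mg]Br
Why: Addition of MeMgBr to the enol lactone carbonyl and collapse of the hemiketalate (Fujimoto–Belleau-type opening) unmask the C15 methyl ketone (C17) together with the regiodefined C1–C2 magnesium enolate 9, which should close ring A by a 6-(enolendo)-exo-trig aldol addition faster than proton transfer can move the enolate; the carbinol centre formed is lost in step 6.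

**Step 6**
Reactants: 10 (1R,3aR,7aR)-7-hydroxy-3a,7-dimethyl-1-(prop-1-en-2-yl)octahydro-5H-inden-5-one
Product: 12 (1R,3aR,7aR)-3a,7-dimethyl-1-(prop-1-en-2-yl)-1,2,3,3a,4,7a-hexahydro-5H-inden-5-one, via tertiary trifluoroacetate 11 (not isolated)
Conditions: (CF3CO)2O, pyridine, DMAP, CH2Cl2, 0 °C; then DBU, 25 °C
Reagents that add atoms: none
Why: Trifluoroacetylation of the tertiary β-hydroxyl and DBU-mediated E1cB elimination through the C1 enolate should give the conjugated C2 enone (C1=C15) without acid, so neither retro-aldol scrambling nor epimerisation of ring-fusion carbon C16 is expected.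

**Step 7**
Reactants: 12 (1R,3aR,7aR)-3a,7-dimethyl-1-(prop-1-en-2-yl)-1,2,3,3a,4,7a-hexahydro-5H-inden-5-one
Product: 13 (1R,3aR,7aR)-1-(3-hydroxyprop-1-en-2-yl)-3a,7-dimethyl-1,2,3,3a,4,7a-hexahydro-5H-inden-5-one
Conditions: SeO2 (0.3 equiv), t-BuOOH, CH2Cl2, 25 °C
Reagents that add atoms: tert-butyl hydroperoxide, CC(C)(C)OO
Why: Catalytic SeO2 effects ene/[2,3]-sigmatropic allylic hydroxylation of the electron-rich 1,1-disubstituted alkene at its methyl group in preference to the methine, while the enone alkene is too electron-poor to react.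

**Step 8**
Reactants: 13 (1R,3aR,7aR)-1-(3-hydroxyprop-1-en-2-yl)-3a,7-dimethyl-1,2,3,3a,4,7a-hexahydro-5H-inden-5-one
Product: 15 4-[(1R,3aR,7aR)-3a,7-dimethyl-5-oxo-2,3,3a,4,5,7a-hexahydro-1H-inden-1-yl]pent-4-enal, via allyl vinyl ether 14 (not isolated)
Conditions: ethyl vinyl ether (solvent), Hg(OAc)2 (cat.), 35 °C; evaporate; PhMe, 140 °C (sealed tube)
Reagents that add atoms: ethyl vinyl ether, C=COCC
Why: Hg(OAc)2-catalysed transfer vinylation gives allyl vinyl ether 14, whose thermal [3,3]-sigmatropic (Claisen) rearrangement forms the C9–C10 bond and, because both termini of the 2-substituted allyl unit are CH2 groups, regenerates the exocyclic methylene on C8 while delivering the C11 aldehyde; no stereocentre is formed.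

**Step 9**
Reactants: 15 4-[(1R,3aR,7aR)-3a,7-dimethyl-5-oxo-2,3,3a,4,5,7a-hexahydro-1H-inden-1-yl]pent-4-enal
Product: 16 (1R,3aR,7aR)-1-[(5S,6R)-5-hydroxy-6-methylocta-1,7-dien-2-yl]-3a,7-dimethyl-1,2,3,3a,4,7a-hexahydro-5H-inden-5-one
Conditions: (+)-(E)-crotyl-B(Ipc)2 (freshly prepared reagent solution, Ipc from (−)-α-pinene), THF, −78 °C; then HOCH2CH2NH2, 25 °C
Reagents that add atoms: (+)-(E)-crotyldiisopinocampheylborane, C/C=C/CB([C@H]1C[C@H]2C[C@@H]([C@@H]1C)C2(C)C)[C@H]1C[C@H]2C[C@@H]([C@@H]1C)C2(C)C
Why: Brown crotylboration through a closed chair transition state: the (E)-crotyl geometry gives the anti relationship of C11–OH and C12–CH3, and the isopinocampheyl groups direct addition to the Re face of the aldehyde (11S,12R) under reagent control, the hindered enone carbonyl being a spectator at −78 °C.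

**Step 10**
Reactants: 16 (1R,3aR,7aR)-1-[(5S,6R)-5-hydroxy-6-methylocta-1,7-dien-2-yl]-3a,7-dimethyl-1,2,3,3a,4,7a-hexahydro-5H-inden-5-one
Product: 17 the C11 tert-butyldimethylsilyl ether of 16
Conditions: TBSCl, imidazole, DMF, 25 °C
Reagents that add atoms: tert-butyldimethylsilyl chloride, CC(C)(C)[Si](C)(C)Cl
Why: Imidazole-promoted silylation of the only hydroxyl group (silyl ether protection) masks C11–OH for the later acetylation and oxidations; mild base leaves the enone untouched.

**Step 11**
Reactants: 17 the C11 tert-butyldimethylsilyl ether of 16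
Product: 18 the 6-iodo enone derived from 17 (iodine on enone α-carbon C1)
Conditions: I2, pyridine–CH2Cl2 (1:1), 25 °C, dark
Reagents that add atoms: iodine, II
Why: Pyridine-mediated α-iodination of the enone (conjugate addition of pyridine, iodination of the enolate, elimination) places iodine on C1, the only enone α-carbon, and isolated alkenes do not add iodine irreversibly under these conditions.

**Step 12**
Reactants: 18 the 6-iodo enone derived from 17
Product: 19 the α′-hydroxy iodo enone (hydroxyl on C3, cis to the angular methyl C18)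
Conditions: KHMDS, THF, −78 °C; 2-(phenylsulfonyl)-3-phenyloxaziridine, −78 °C; sat. aq. NH4Cl; then DBU (cat.), PhMe, 25 °C
Reagents that add atoms: 2-(phenylsulfonyl)-3-phenyloxaziridine, O=S(=O)(N1OC1c1ccccc1)c1ccccc1
Why: Kinetic deprotonation occurs at C3, the only α′ position, and oxidation of the potassium dienolate by the N-sulfonyloxaziridine (Davis hydroxylation) gives the α′-hydroxy enone; DBU should then equilibrate C3 through the enediol to the pseudo-equatorial alcohol cis to C18, the epimer being destabilised by a syn-axial contact with C7.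

**Step 13**
Reactants: 19 the α′-hydroxy iodo enone
Product: 20 the iodo trans-diol (C2–OH trans to C3–OH)
Conditions: Me4NBH(OAc)3, MeCN–AcOH (1:1), −20 °C
Reagents that add atoms: none
Why: Exchange of the C3 hydroxyl onto the triacetoxyborohydride and intramolecular hydride delivery to the neighbouring carbonyl from the same face (Evans–Saksena hydroxyl-directed reduction) should give the 1,2-reduction product with C2–OH trans to C3–OH.

**Step 14**
Reactants: 20 the iodo trans-diol
Product: 21 the iodo diacetate (C2 and C3 acetates)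
Conditions: Ac2O, Et3N, DMAP (cat.), CH2Cl2, 25 °C
Reagents that add atoms: acetic anhydride, CC(=O)OC(C)=O
Why: DMAP-catalysed acylation esterifies both secondary hydroxyls, including the hindered neopentyl C3–OH; the silyl ether and the alkenyl iodide are inert.

**Step 15**
Reactants: 21 the iodo diacetate
Product: 23 the primary alcohol (C14–OH), via alkylborane 22 (not isolated)
Conditions: Sia2BH (disiamylborane, preformed), THF, 0 °C; then H2O2, pH 7 phosphate buffer, 0 to 25 °C
Reagents that add atoms: hydrogen peroxide, OO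
Why: Disiamylborane hydroborates the monosubstituted terminal alkene (anti-Markovnikov hydroboration–oxidation) much faster than the hindered 1,1-disubstituted C8 methylene or the tetrasubstituted iodoalkene, and buffered peroxide keeps the acetates intact.

**Step 16**
Reactants: 23 the primary alcohol
Product: 24 the C14 aldehyde
Conditions: Dess–Martin periodinane, pyridine, CH2Cl2, 25 °C
Reagents that add atoms: none
Why: Dess–Martin oxidation converts the primary alcohol into the aldehyde under buffered, non-epimerising conditions; the nearest stereocentre (C12) is β to the carbonyl.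

**Step 17**
Reactants: 24 the C14 aldehyde
Product: 26 the macrocyclic allylic alcohol (11-O-TBS, both C14 epimers), via alkenylchromium species 25 (not isolated)
Conditions: CrCl2 (10 equiv), NiCl2 (1 mol %), DMSO–THF (3:1), 2 mM, 25 °C
Reagents that add atoms: none
Why: Oxidative addition of zerovalent nickel (formed in situ) into the C1–I bond, transmetalation to trivalent chromium and addition of alkenylchromium 25 to the tethered aldehyde (Nozaki–Hiyama–Kishi reaction) should close the eleven-membered ring under high dilution with tolerance of the acetates; the C14 configuration is not relied on because steps 18 and 19 reset it.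

**Step 18**
Reactants: 26 the macrocyclic allylic alcohol (both C14 epimers)
Product: 27 the macrocyclic C14 enone
Conditions: Dess–Martin periodinane, pyridine, CH2Cl2, 0 to 25 °C
Reagents that add atoms: none
Why: Dess–Martin oxidation of the allylic alcohol converges both epimers on one enone without affecting acetates, silyl ether or alkenes.

**Step 19**
Reactants: 27 the macrocyclic C14 enone
Product: 28 the 11-O-TBS ether of the target (14S)
Conditions: (R)-2-methyl-CBS-oxazaborolidine (20 mol %), catecholborane, PhMe, −78 °C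
Reagents that add atoms: none
Why: Corey–Bakshi–Shibata reduction: the (R)-oxazaborolidine binds the ketone with the bulky tetrasubstituted alkenyl group as the large substituent and should deliver hydride to the face that gives the (14S)-allylic alcohol under reagent control, and catecholborane neither hydroborates the alkenes nor reduces the acetates at −78 °C.

**Step 20**
Reactants: 28 the 11-O-TBS ether of the target
Product: 29 CNP0114864.2, (2R,3R,4S,7R,11S,12R,14S,16S)-2,3-diacetoxytrinervita-1(15),8(19)-diene-11,14-diol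
Conditions: HF·pyridine, pyridine, THF, 0 to 25 °C
Reagents that add atoms: none
Why: Fluoride cleaves the Si–O bond of the secondary silyl ether (desilylation) while the acetates and the allylic alcohol are stable to buffered HF·pyridine.

**Compound list**

1 | (R)-(−)-carvone | CC1=CC[C@H](CC1=O)C(C)=C | starting material
2 | lithium (5R)-2-methyl-5-(prop-1-en-2-yl)cyclohex-1-en-1-olate | [Li]OC1=C(C)CC[C@@H](C(C)=C)C1 | intermediate (not isolated)
3 | (2R,5R)-2-methyl-5-(prop-1-en-2-yl)-2-(prop-2-yn-1-yl)cyclohexan-1-one | O=C1[C@@](C)(CC#C)CC[C@@H](C(C)=C)C1 | intermediate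
4 | (3R,6R)-6-methyl-3-(prop-1-en-2-yl)-6-(prop-2-yn-1-yl)-2-(trifluoroacetyl)cyclohexan-1-one (C2 epimers/enol) | O=C1[C@@](C)(CC#C)CC[C@@H](C(C)=C)C1C(=O)C(F)(F)F | intermediate (not isolated)
5 | (3S,6R)-2-diazo-6-methyl-3-(prop-1-en-2-yl)-6-(prop-2-yn-1-yl)cyclohexan-1-one | O=C1[C@@](C)(CC#C)CC[C@@H](C(C)=C)C1=[N+]=[N-] | intermediate
6 | ketene: [2-methyl-5-(prop-1-en-2-yl)-2-(prop-2-yn-1-yl)cyclopentylidene]methanone, propargyl cis to isopropenyl | C#CC[C@@]1(C)CC[C@@H](C(C)=C)C1=C=O | intermediate (not isolated)
7 | (1R,2R,5R)-2-methyl-5-(prop-1-en-2-yl)-2-(prop-2-yn-1-yl)cyclopentane-1-carboxylic acid | C#CC[C@@]1(C)CC[C@@H](C(C)=C)[C@H]1C(=O)O | intermediate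
8 | (4aR,7R,7aR)-4a-methyl-3-methylidene-7-(prop-1-en-2-yl)hexahydrocyclopenta[c]pyran-1(3H)-one | [C@]12(C)CC[C@@H](C(C)=C)[C@H]1C(=O)OC(=C)C2 | intermediate
9 | bromomagnesium enolate of the ring-opened 1,5-diketone (acetyl on C16, 2-oxidoallyl on C4) | C=C(O[Mg]Br)C[C@@]1(C)CC[C@@H](C(C)=C)[C@H]1C(C)=O | intermediate (not isolated)
10 | (1R,3aR,7aR)-7-hydroxy-3a,7-dimethyl-1-(prop-1-en-2-yl)octahydro-5H-inden-5-one (carbinol centre unspecified) | [C@]12(C)CC[C@@H](C(C)=C)[C@H]1C(C)(O)CC(=O)C2 | intermediate
11 | tertiary trifluoroacetate of 10 | [C@]12(C)CC[C@@H](C(C)=C)[C@H]1C(C)(OC(=O)C(F)(F)F)CC(=O)C2 | intermediate (not isolated)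
12 | (1R,3aR,7aR)-3a,7-dimethyl-1-(prop-1-en-2-yl)-1,2,3,3a,4,7a-hexahydro-5H-inden-5-one | [C@]12(C)CC[C@@H](C(C)=C)[C@H]1C(C)=CC(=O)C2 | intermediate
13 | (1R,3aR,7aR)-1-(3-hydroxyprop-1-en-2-yl)-3a,7-dimethyl-1,2,3,3a,4,7a-hexahydro-5H-inden-5-one | [C@]12(C)CC[C@@H](C(CO)=C)[C@H]1C(C)=CC(=O)C2 | intermediate
14 | vinyl ether of 13 | [C@]12(C)CC[C@@H](C(COC=C)=C)[C@H]1C(C)=CC(=O)C2 | intermediate (not isolated)
15 | 4-[(1R,3aR,7aR)-3a,7-dimethyl-5-oxo-2,3,3a,4,5,7a-hexahydro-1H-inden-1-yl]pent-4-enal | [C@]12(C)CC[C@@H](C(=C)CCC=O)[C@H]1C(C)=CC(=O)C2 | intermediate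
16 | (1R,3aR,7aR)-1-[(5S,6R)-5-hydroxy-6-methylocta-1,7-dien-2-yl]-3a,7-dimethyl-1,2,3,3a,4,7a-hexahydro-5H-inden-5-one | [C@]12(C)CC[C@@H](C(=C)CC[C@H](O)[C@H](C)C=C)[C@H]1C(C)=CC(=O)C2 | intermediate
17 | C11 tert-butyldimethylsilyl ether of 16 | [C@]12(C)CC[C@@H](C(=C)CC[C@H](O[Si](C)(C)C(C)(C)C)[C@H](C)C=C)[C@H]1C(C)=CC(=O)C2 | intermediate
18 | 6-iodo enone from 17 (iodine on C1) | [C@]12(C)CC[C@@H](C(=C)CC[C@H](O[Si](C)(C)C(C)(C)C)[C@H](C)C=C)[C@H]1C(C)=C(I)C(=O)C2 | intermediate
19 | α′-hydroxy iodo enone (C3–OH cis to the angular methyl) | [C@]12(C)CC[C@@H](C(=C)CC[C@H](O[Si](C)(C)C(C)(C)C)[C@H](C)C=C)[C@H]1C(C)=C(I)C(=O)[C@@H]2O | intermediate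
20 | iodo trans-diol (C2–OH trans to C3–OH) | [C@]12(C)CC[C@@H](C(=C)CC[C@H](O[Si](C)(C)C(C)(C)C)[C@H](C)C=C)[C@H]1C(C)=C(I)[C@@H](O)[C@@H]2O | intermediate
21 | iodo diacetate | [C@]12(C)CC[C@@H](C(=C)CC[C@H](O[Si](C)(C)C(C)(C)C)[C@H](C)C=C)[C@H]1C(C)=C(I)[C@@H](OC(C)=O)[C@@H]2OC(C)=O | intermediate
22 | alkyl(disiamyl)borane from 21 (boron on C14) | [C@]12(C)CC[C@@H](C(=C)CC[C@H](O[Si](C)(C)C(C)(C)C)[C@H](C)CCB(C(C)C(C)C)C(C)C(C)C)[C@H]1C(C)=C(I)[C@@H](OC(C)=O)[C@@H]2OC(C)=O | intermediate (not isolated)
23 | primary alcohol (C14–OH) | [C@]12(C)CC[C@@H](C(=C)CC[C@H](O[Si](C)(C)C(C)(C)C)[C@H](C)CCO)[C@H]1C(C)=C(I)[C@@H](OC(C)=O)[C@@H]2OC(C)=O | intermediate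
24 | C14 aldehyde | [C@]12(C)CC[C@@H](C(=C)CC[C@H](O[Si](C)(C)C(C)(C)C)[C@H](C)CC=O)[C@H]1C(C)=C(I)[C@@H](OC(C)=O)[C@@H]2OC(C)=O | intermediate
25 | alkenylchromium dichloride from 24 (chromium on C1) | [C@]12(C)CC[C@@H](C(=C)CC[C@H](O[Si](C)(C)C(C)(C)C)[C@H](C)CC=O)[C@H]1C(C)=C([Cr](Cl)Cl)[C@@H](OC(C)=O)[C@@H]2OC(C)=O | intermediate (not isolated)
26 | macrocyclic allylic alcohol, 11-O-TBS, both C14 epimers | C=C1CC[C@H](O[Si](C)(C)C(C)(C)C)[C@H](C)CC(O)C2=C(C)[C@@H]3[C@H]1CC[C@]3(C)[C@@H](OC(C)=O)[C@@H]2OC(C)=O | intermediate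
27 | macrocyclic C14 enone, 11-O-TBS | C=C1CC[C@H](O[Si](C)(C)C(C)(C)C)[C@H](C)CC(=O)C2=C(C)[C@@H]3[C@H]1CC[C@]3(C)[C@@H](OC(C)=O)[C@@H]2OC(C)=O | intermediate
28 | 11-O-TBS ether of the target (14S) | C=C1CC[C@H](O[Si](C)(C)C(C)(C)C)[C@H](C)C[C@H](O)C2=C(C)[C@@H]3[C@H]1CC[C@]3(C)[C@@H](OC(C)=O)[C@@H]2OC(C)=O | intermediate
29 | CNP0114864.2, (2R,3R,4S,7R,11S,12R,14S,16S)-2,3-diacetoxytrinervita-1(15),8(19)-diene-11,14-diol | C=C1CC[C@H](O)[C@H](C)C[C@H](O)C2=C(C)[C@@H]3[C@H]1CC[C@]3(C)[C@@H](OC(C)=O)[C@@H]2OC(C)=O | target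

**Step count and risks**

Total step count: 20. Longest linear sequence: 20 steps from (R)-carvone (the route is fully linear).

Steps most likely to fail:

1. Step 17 (ring closure). Intermolecular coupling, proto-demetalation of the alkenylchromium or reductive loss of the aldehyde may outrun closure of the strained eleven-membered ring. The fallback sets out from aldehyde 24 and returns at enone 27. Pinnick oxidation (NaClO2, NaH2PO4, 2-methylbut-2-ene) would give carboxylic acid F1, and coupling with MeNHOMe·HCl (EDC, DMAP) would give Weinreb amide F2. Iodine–magnesium exchange with i-PrMgCl·LiCl (THF, −40 °C, high dilution) would then form alkenylmagnesium chloride F3, which acylates itself intramolecularly on the N-methoxy-N-methylamide through a chelated tetrahedral intermediate. This gives 27 directly, so no aldehyde is exposed to a reducing metal and step 18 is not needed.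

2. Step 5 (ring A). Over-addition of the Grignard reagent to the liberated methyl ketone, or proton transfer within keto enolate 9 followed by the alternative aldol closure (C17 onto C2), would give the regioisomeric cyclohexenone. The fallback sets out from acid 7 and returns at enone 12. MeLi (3.2 equiv, THF, 0 °C) would convert the acid into methyl ketone F4. CuI-catalysed aerobic coupling of the terminal alkyne with diethyl phosphite (Et3N, DMSO, air) would give alkynylphosphonate F5, and PdCl2-catalysed hydration (aq. dioxane) would give β-ketophosphonate F6. Intramolecular Horner–Wadsworth–Emmons olefination (LiCl, DBU, MeCN) of the C15 ketone by the phosphonate carbon then closes ring A with the regiochemistry fixed by the position of phosphorus.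

3. Step 3 (key step). Poor facial selectivity in the protonation of the ketene hydrate would erode the configuration at C16. The fallback sets out from diazo ketone 5 and returns at enol lactone 8. The photolysate containing the C1-epimeric acid F7 would be taken through the AuCl cyclisation of step 4, in which F7 gives the trans-fused enol lactone F8. The lactone mixture would then be equilibrated with DBU (PhMe, 60 °C) through the lactone enolate to the more stable cis-fused lactone 8, replacing kinetic protonation by thermodynamic control of the ring fusion.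

**Further compounds**

F1 | step 17 | carboxylic acid from aldehyde 24 (C14 acid) | [C@]12(C)CC[C@@H](C(=C)CC[C@H](O[Si](C)(C)C(C)(C)C)[C@H](C)CC(=O)O)[C@H]1C(C)=C(I)[C@@H](OC(C)=O)[C@@H]2OC(C)=O
F2 | step 17 | N-methoxy-N-methylamide of F1 | [C@]12(C)CC[C@@H](C(=C)CC[C@H](O[Si](C)(C)C(C)(C)C)[C@H](C)CC(=O)N(C)OC)[C@H]1C(C)=C(I)[C@@H](OC(C)=O)[C@@H]2OC(C)=O
F3 | step 17 | alkenylmagnesium chloride from F2 (magnesium on C1, not isolated) | [C@]12(C)CC[C@@H](C(=C)CC[C@H](O[Si](C)(C)C(C)(C)C)[C@H](C)CC(=O)N(C)OC)[C@H]1C(C)=C([Mg]Cl)[C@@H](OC(C)=O)[C@@H]2OC(C)=O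
F4 | step 5 | 1-[(1R,2R,5R)-2-methyl-5-(prop-1-en-2-yl)-2-(prop-2-yn-1-yl)cyclopentyl]ethan-1-one | C#CC[C@@]1(C)CC[C@@H](C(C)=C)[C@H]1C(C)=O
F5 | step 5 | diethyl alkynylphosphonate from F4 | CCOP(=O)(OCC)C#CC[C@@]1(C)CC[C@@H](C(C)=C)[C@H]1C(C)=O
F6 | step 5 | diethyl β-ketophosphonate from F5 | CCOP(=O)(OCC)CC(=O)C[C@@]1(C)CC[C@@H](C(C)=C)[C@H]1C(C)=O
F7 | step 3 | (1S,2R,5R)-2-methyl-5-(prop-1-en-2-yl)-2-(prop-2-yn-1-yl)cyclopentane-1-carboxylic acid | C#CC[C@@]1(C)CC[C@@H](C(C)=C)[C@@H]1C(=O)O
F8 | step 3 | (4aR,7R,7aS)-4a-methyl-3-methylidene-7-(prop-1-en-2-yl)hexahydrocyclopenta[c]pyran-1(3H)-one (trans-fused) | [C@]12(C)CC[C@@H](C(C)=C)[C@@H]1C(=O)OC(=C)C2
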